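**Retrosynthetic overview** (locants follow the azulene numbering of the target)
1. O4 salicylate ⇐ acyl transfer to the secondary alcohol of the 3,4-diol; C4 carbinol ⇐ hydroxyl-directed reduction of a β-hydroxy ketone.
2. Seven-membered ring ⇐ C4–C5 bond by intramolecular rhodium-catalysed hydroacylation of a 4,6-dienal; this places C6=C7 and saturates C8.
3. Cyclopentane plus fused β-lactone ⇐ one aldol-lactonisation of an acyclic keto acid (C3–C3a and O3–C4 bonds), fixing C3 and C3a.
4. Keto acid ⇐ retro-Claisen opening of a 2-acylcyclopentanone; quaternary C8a ⇐ copper-catalysed asymmetric conjugate addition of a dienylalane to 3-methylcyclopent-2-enone.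
5. Ring order: cyclopentane and β-lactone together (step 3), lactone opened (step 4), cycloheptene last (step 6).

Assumption: of the two enantioselective steps, step 1 calls for the ligand enantiomer that gives 4, and in step 3 the catalyst enantiomer written is taken to give the configuration drawn; if its sense of induction is the opposite, its mirror image is used.

**Step 1**
Reactants: 1 3-methylcyclopent-2-en-1-one; 2 2-methylbut-1-en-3-yne
Product: 4 (3S)-3-methyl-3-[(1E)-3-methylbuta-1,3-dien-1-yl]cyclopentan-1-one, via dienylalane 3 (not isolated)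
Conditions: 2, iBu2AlH, hexane, 55 °C; then 1, CuCl2·2H2O (5 mol %), chiral sulfonate-bearing N-heterocyclic carbene ligand (from its imidazolinium salt, 5 mol %), THF, −30 °C; aq. HCl work-up
Reagents that add atoms: none
Why: syn-hydroalumination gives the E-dienylalane, and copper-catalysed asymmetric conjugate addition of alkenylaluminium reagents to β-substituted cyclopentenones (known reaction type) delivers it to one face of C3, setting the quaternary (S) centre (C8a of the target).

**Step 2**
Reactants: 4 (3S)-3-methyl-3-[(1E)-3-methylbuta-1,3-dien-1-yl]cyclopentan-1-one; 5 2-methylpropanoyl chloride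
Product: 7 (3S)-3,7-dimethyl-3-[(1E)-3-methylbuta-1,3-dien-1-yl]-6-oxooctanoic acid, via acyl ketone 6 (not isolated)
Conditions: MgBr2·OEt2, iPr2NEt, CH2Cl2, 23 °C; then solvent exchange, KOH, MeOH/H2O, 65 °C; then aq. HCl to pH 3
Reagents that add atoms: potassium hydroxide, [K+].[OH-]
Why: soft-enolisation C-acylation occurs at the less hindered α-carbon remote from the quaternary centre, and hydroxide then attacks the ring carbonyl of the 2-acylcyclopentanone in a retro-Claisen ring cleavage (Hünig-type), leaving the quaternary centre untouched.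

**Step 3**
Reactants: 7 (3S)-3,7-dimethyl-3-[(1E)-3-methylbuta-1,3-dien-1-yl]-6-oxooctanoic acid
Product: 9 (1R,2R,5R)-2-methyl-2-[(1E)-3-methylbuta-1,3-dien-1-yl]-5-(propan-2-yl)-6-oxabicyclo[3.2.0]heptan-7-one, via tosyl mixed anhydride 8 (not isolated)
Conditions: TsCl (1.3 equiv), (R)-HBTM (20 mol %), LiCl (1 equiv), iPr2NEt (4 equiv), CH2Cl2, 23 °C
Reagents that add atoms: none
Why: nucleophile-catalysed aldol-lactonisation of a keto acid (Romo-type) closes the cyclopentane and the β-lactone in one operation: the isothiourea-bound ammonium enolate adds to the isopropyl ketone and the tertiary alkoxide closes on the acyl ammonium; the cis O/acyl relationship at C5/C1 is forced by the four-membered ring, the absolute sense is set by the catalyst, and the lactone forms on the face of the methyl group, anti to the larger dienyl group.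

**Step 4**
Reactants: 9 (1R,2R,5R)-2-methyl-2-[(1E)-3-methylbuta-1,3-dien-1-yl]-5-(propan-2-yl)-6-oxabicyclo[3.2.0]heptan-7-one
Product: 10 (1R,2S,3R)-2-(hydroxymethyl)-3-methyl-3-[(1E)-3-methylbuta-1,3-dien-1-yl]-1-(propan-2-yl)cyclopentan-1-ol
Conditions: LiAlH4, Et2O, 0 °C
Reagents that add atoms: none
Why: hydride reduction of the strained lactone at the acyl carbon releases the tertiary alcohol and a primary alcohol without touching any stereocentre or the diene.

**Step 5**
Reactants: 10 (1R,2S,3R)-2-(hydroxymethyl)-3-methyl-3-[(1E)-3-methylbuta-1,3-dien-1-yl]-1-(propan-2-yl)cyclopentan-1-ol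
Product: 11 (1R,2R,5R)-2-hydroxy-5-methyl-5-[(1E)-3-methylbuta-1,3-dien-1-yl]-2-(propan-2-yl)cyclopentane-1-carbaldehyde
Conditions: TEMPO (10 mol %), PhI(OAc)2, CH2Cl2, 23 °C
Reagents that add atoms: none
Why: oxoammonium (TEMPO) oxidation is selective for the primary alcohol over the tertiary one and is mild enough to avoid epimerisation at the α-carbon or retro-aldol cleavage.

**Step 6**
Reactants: 11 (1R,2R,5R)-2-hydroxy-5-methyl-5-[(1E)-3-methylbuta-1,3-dien-1-yl]-2-(propan-2-yl)cyclopentane-1-carbaldehyde
Product: 12 (3R,3aR,8aR)-3-hydroxy-6,8a-dimethyl-3-(propan-2-yl)-2,3,3a,5,8,8a-hexahydroazulen-4(1H)-one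
Conditions: [Rh(dppe)]ClO4 (10 mol %), ClCH2CH2Cl, 65 °C
Reagents that add atoms: none
Why: in the rhodium-catalysed intramolecular hydroacylation of a 4,6-dienal (known route to cycloheptenones) the acyl-rhodium hydride puts H on C8 and the η3-allyl rhodium closes at the far terminus C5, giving the ring with C6=C7; the trans formyl/dienyl pair becomes the trans ring fusion and no new stereocentre forms.

**Step 7**
Reactants: 12 (3R,3aR,8aR)-3-hydroxy-6,8a-dimethyl-3-(propan-2-yl)-2,3,3a,5,8,8a-hexahydroazulen-4(1H)-one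
Product: 13 (3R,3aS,4S,8aR)-6,8a-dimethyl-3-(propan-2-yl)-1,2,3,3a,4,5,8,8a-octahydroazulene-3,4-diol
Conditions: Me4NBH(OAc)3, MeCN/AcOH 1:1, −30 °C
Reagents that add atoms: none
Why: in this hydroxyl-directed reduction (Evans–Saksena type) the C3 hydroxyl binds boron and delivers hydride intramolecularly to the face of the C4 carbonyl on which O3 lies, giving the 1,3-anti diol with the (4S) carbinol.

**Step 8**
Reactants: 13 (3R,3aS,4S,8aR)-6,8a-dimethyl-3-(propan-2-yl)-1,2,3,3a,4,5,8,8a-octahydroazulene-3,4-diol; 14 2,2-dimethyl-4H-1,3-benzodioxin-4-one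
Product: 15 (3R,3aS,4S,8aR)-3-hydroxy-6,8a-dimethyl-3-(propan-2-yl)-1,2,3,3a,4,5,8,8a-octahydroazulen-4-yl 2-hydroxybenzoate
Conditions: NaN(SiMe3)2 (1.1 equiv), THF, 0 °C; then 14, 0 → 23 °C; aq. NH4Cl
Reagents that add atoms: none
Why: the secondary alkoxide (the tertiary one is too hindered to acylate) opens the salicylic acid acetonide at its ester carbonyl, losing acetone and giving the free-phenol salicylate directly (transesterification) with retention at C4.

**Compound list**
1 | 3-methylcyclopent-2-en-1-one | CC1=CC(=O)CC1 | starting material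
2 | 2-methylbut-1-en-3-yne | C=C(C)C#C | starting material
3 | diisobutyl[(1E)-3-methylbuta-1,3-dien-1-yl]alumane | C=C(C)/C=C/[Al](CC(C)C)CC(C)C | intermediate (not isolated)
4 | (3S)-3-methyl-3-[(1E)-3-methylbuta-1,3-dien-1-yl]cyclopentan-1-one | C=C(C)/C=C/[C@@]1(C)CCC(=O)C1 | intermediate
5 | 2-methylpropanoyl chloride | CC(C)C(Cl)=O | starting material
6 | (4S)-4-methyl-4-[(1E)-3-methylbuta-1,3-dien-1-yl]-2-(2-methylpropanoyl)cyclopentan-1-one (C2 epimers and enol form) | C=C(C)/C=C/[C@@]1(C)CC(C(=O)C(C)C)C(=O)C1 | intermediate (not isolated)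
7 | (3S)-3,7-dimethyl-3-[(1E)-3-methylbuta-1,3-dien-1-yl]-6-oxooctanoic acid | C=C(C)/C=C/[C@@](CC(=O)O)(C)CCC(=O)C(C)C | intermediate
8 | (3S)-3,7-dimethyl-3-[(1E)-3-methylbuta-1,3-dien-1-yl]-6-oxooctanoic 4-methylbenzenesulfonic anhydride | C=C(C)/C=C/[C@@](CC(=O)OS(=O)(=O)c1ccc(C)cc1)(C)CCC(=O)C(C)C | intermediate (not isolated)
9 | (1R,2R,5R)-2-methyl-2-[(1E)-3-methylbuta-1,3-dien-1-yl]-5-(propan-2-yl)-6-oxabicyclo[3.2.0]heptan-7-one | C=C(C)/C=C/[C@@]1(C)CC[C@]2(C(C)C)OC(=O)[C@H]12 | intermediate
10 | (1R,2S,3R)-2-(hydroxymethyl)-3-methyl-3-[(1E)-3-methylbuta-1,3-dien-1-yl]-1-(propan-2-yl)cyclopentan-1-ol | C=C(C)/C=C/[C@@]1(C)CC[C@@](O)(C(C)C)[C@@H]1CO | intermediate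
11 | (1R,2R,5R)-2-hydroxy-5-methyl-5-[(1E)-3-methylbuta-1,3-dien-1-yl]-2-(propan-2-yl)cyclopentane-1-carbaldehyde | C=C(C)/C=C/[C@@]1(C)CC[C@@](O)(C(C)C)[C@@H]1C=O | intermediate
12 | (3R,3aR,8aR)-3-hydroxy-6,8a-dimethyl-3-(propan-2-yl)-2,3,3a,5,8,8a-hexahydroazulen-4(1H)-one | CC1=CC[C@@]2(C)CC[C@@](O)(C(C)C)[C@@H]2C(=O)C1 | intermediate
13 | (3R,3aS,4S,8aR)-6,8a-dimethyl-3-(propan-2-yl)-1,2,3,3a,4,5,8,8a-octahydroazulene-3,4-diol | CC1=CC[C@@]2(C)CC[C@@](O)(C(C)C)[C@@H]2[C@@H](O)C1 | intermediate
14 | 2,2-dimethyl-4H-1,3-benzodioxin-4-one | CC1(C)OC(=O)c2ccccc2O1 | starting material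
15 | (3R,3aS,4S,8aR)-3-hydroxy-6,8a-dimethyl-3-(propan-2-yl)-1,2,3,3a,4,5,8,8a-octahydroazulen-4-yl 2-hydroxybenzoate | CC1=CC[C@@]2(C)CC[C@@](O)(C(C)C)[C@@H]2[C@@H](OC(=O)c2ccccc2O)C1 | target

**Step count and risks**
Total steps: 8. Longest linear sequence: 8 (the route is fully linear from 1).

Steps most likely to fail:

Step 3. The isopropyl ketone is hindered and may react slowly with the ammonium enolate, and the methyl/dienyl pair on the neighbouring quaternary carbon gives only a small intrinsic facial bias. The fallback sets out from 7 and comes back at 9. Acid 7 is condensed with benzenethiol (dicyclohexylcarbodiimide, cat. DMAP, CH2Cl2) to give S-phenyl (3S)-3,7-dimethyl-3-[(1E)-3-methylbuta-1,3-dien-1-yl]-6-oxooctanethioate F3. LiN(SiMe3)2 in THF at −78 °C then forms the more acidic thioester enolate, which adds to the ketone, and the alkoxide expels thiophenolate (thiol ester enolate β-lactonisation, Danheiser-type). Carbocycle and lactone again close in one operation, now with a more reactive metal enolate under substrate control.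

Step 6. Closure at C7 to a vinylcyclopentanone, decarbonylation or migration of the new alkene into conjugation can compete. The fallback sets out from 11 and comes back at 12 and leaves the organometallic manifold: thiol-catalysed radical-chain hydroacylation (tert-dodecanethiol, AIBN, chlorobenzene, 80 °C). The acyl radical adds 7-endo to the diene terminus C5 and the allyl radical takes hydrogen at C8, giving the same β,γ-unsaturated ketone; no new compound is made on this path (F0).

Step 1. Hydroalumination of the conjugated enyne may give alkynylalane by deprotonation, and the enantioselectivity of alkenyl transfer to a cyclopentenone is not assured. The fallback sets out from 2 and comes back at 4, reversing the order in which the two groups reach the quaternary carbon. Zirconium-catalysed hydroboration of 2 with pinacolborane (Cp2Zr(H)Cl cat.) gives 4,4,5,5-tetramethyl-2-[(1E)-3-methylbuta-1,3-dien-1-yl]-1,3,2-dioxaborolane F1. Suzuki coupling with 3-bromocyclopent-2-en-1-one (BrC1=CC(=O)CC1; Pd(PPh3)4, K2CO3, dioxane/H2O) gives 3-[(1E)-3-methylbuta-1,3-dien-1-yl]cyclopent-2-en-1-one F2. Copper-catalysed asymmetric 1,4-addition of AlMe3 (Cu(OTf)2, chiral phosphoramidite ligand, Et2O, −30 °C; aluminium reagents favour 1,4- over 1,6-addition on such dienones) then installs the methyl group to give 4.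

**Further compounds**
F1 | step 1 | 4,4,5,5-tetramethyl-2-[(1E)-3-methylbuta-1,3-dien-1-yl]-1,3,2-dioxaborolane | C=C(C)/C=C/B1OC(C)(C)C(C)(C)O1
F2 | step 1 | 3-[(1E)-3-methylbuta-1,3-dien-1-yl]cyclopent-2-en-1-one | C=C(C)/C=C/C1=CC(=O)CC1
F3 | step 3 | S-phenyl (3S)-3,7-dimethyl-3-[(1E)-3-methylbuta-1,3-dien-1-yl]-6-oxooctanethioate | C=C(C)/C=C/[C@@](CC(=O)Sc1ccccc1)(C)CCC(=O)C(C)C
F0 | step 6 | none | none
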